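(The data are calculated with made-up constants; noise was put on by code.)

The south-east run is this very flask, charged with 20 mM of solid substrate and followed up to 3.00 d. You want [isomer of the product]/[target] at the times asked below.

- south-east: solid substrate 20 mM; the very flask that is asked about, followed so far
- flask: solid substrate 20 mM; time 15 d

south-east run (percent of the solid substrate charged)

| time / d | isomer of the product / % | target / % |
|---|---|---|
| 0.250 | 9.7 | 0 |
| 0.833 | 32.5 | 0.9 |
| 1.25 | 47.9 | 0.4 |
| 2.00 | 75.7 | 2.9 |
| 3.00 | 89.2 | 3.0 |

(each reading ± 1 percentage point)

- as a solid, counted per litre of solution: solid substrate
- at the start none of the solid substrate is in solution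

* ratio of isomer of the product to target at 1.5 h
* ratio of isomer of the product to target at 20 h
* ratio of isomer of the product to target at 15 d

Single readings of this flask give a puzzle: the ratio reads 36.1 at 0.833 d but 120 at 1.25 d. The puzzle clears up when you look at the target reading at 1.25 d: 0.4 % is less than its scatter of 1 percentage point. One standard deviation up, that reading gives

ratio = 34.2,

so the two readings need not disagree. The last two target readings stand above the scatter, so I pool them into the late ratio, the summed isomer over the summed target of those readings:

late ratio = 27.9, from 22.5 to 36.8 for one standard deviation of the summed target readings.

My own reckoning freezes the ratio of this flask there up to 15 d; it gives no number for 1.5 h or 20 h.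

The forecast gives 40, 38 and 30, on these grounds: “I take parallel formation as the central guess because it is simpler”.

The flask gives 5.32, 28.6 and 36.1.

    starting material → intermediate (k = 0.200 /h)
    intermediate ⇌ target (K = 0.360, k = 4.50 /h)
    intermediate ⇌ isomer of the product (K = 13.0, k = 2.50 /h)
    solid substrate ⇌ starting material, rate k4*(cs4 - [starting material]) while solid is left; crystals form when [starting material] > cs4 (solubility = 1.90 mM, k = 3.00 /h)
    starting material + target → side product (k = 6.40 /M/h)
    starting material → decomposition product (k = 1.80 × 10⁻⁴ /h)

At 1.50 d this flask still held 27.1 % of solid substrate, and the turning of intermediate into isomer of the product had 63 % of its turnover up to 15 d behind it. By 7.50 d the solid substrate stood at 0 %, with isomer at 88.8 % and target at 2.46 %, as at 15 d. This flask's ratio of 36.1 at 15 d equals the constant of the isomer step over that of the target step, 36.1, which is thermodynamic control. The late ratio, a reading, turns this flask's 88.8 % of isomer into 3.18 % of target, and the flask holds 2.46 %. The neighbour flask with 5.0 mM of solid substrate reads 5.32 at 1.5 h and 36.1 at 15 d; the late ratio turns its 89.9 % of isomer into 3.22 % of target, and it holds 2.49 %.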